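Ring B of the target is a cyclohexene whose C6=C7 bond lies across from the ring-fusion bond C5–C10 and from C8–C9, so it is cut at those two bonds with the C1–C4 chain of ring A as tether. One thermal intramolecular [4+2] reaction of an acyclic (2E,4E,10E)-trienoate then closes rings A and B and sets C5, C8, C9 and C10 together. The precursor carries the dienoate as an acid-labile (S)-1-(4-methoxyphenyl)ethyl ester, which turns the two enantiomeric folding modes into separable diastereomers and leaves in the last step, and a silyl ether at C12. Afterwards C8 is epimerized and the C13–C16 unit is joined by Negishi coupling.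

Key step: step 9

Remark: atoms carry labdane numbers (ring A = C1–C5 and C10; ring B = C5–C10; side chain C11–C16 on C9; C17 on C8; C20 on C10), and in these numbers the target is (5R,8S,9R,10S,13E). No facial induction by the ester auxiliary is assumed; it serves as a handle for separating diastereomers, and the numbered starting materials are taken as commercial.

Step 1
Reactants: 1 5-chloropent-1-yne; 2 ethylene oxide
Product: 5 (E)-7-chloro-4-methylhept-3-en-1-ol, via alkenyldimethylalane 3 (not isolated), via lithium alkenyl(butyl)dimethylaluminate 4 (not isolated)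
Conditions: AlMe3 (2.5 equiv), Cp2ZrCl2 (0.25 equiv), CH2Cl2, 0 °C to rt; volatiles removed, hexane; n-BuLi (1.0 equiv), THF, −78 °C; 2 (3 equiv), −78 °C to rt; 1 M HCl, 0 °C
Reagents that add atoms: trimethylaluminium, C[Al](C)C
Why: Zirconocene-catalysed Negishi carboalumination adds methyl and aluminium syn across the terminal alkyne with the methyl on the internal carbon, and the alanate made with n-BuLi opens the epoxide with retention at the alkenyl carbon, so the (E)-trisubstituted alkene with C20 cis to C11 is fixed here while the primary chloride stays untouched.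

Step 2
Reactants: 5 (E)-7-chloro-4-methylhept-3-en-1-ol
Product: 6 tert-butyl{[(E)-7-chloro-4-methylhept-3-en-1-yl]oxy}dimethylsilane
Conditions: TBSCl, imidazole, CH2Cl2, rt
Reagents that add atoms: tert-butyldimethylsilyl chloride, CC(C)(C)[Si](C)(C)Cl
Why: Silylation of the primary alcohol (silyl ether protection) masks the only protic group before the carbanion chemistry of step 4.

Step 3
Reactants: 6 tert-butyl{[(E)-7-chloro-4-methylhept-3-en-1-yl]oxy}dimethylsilane
Product: 7 tert-butyl{[(E)-7-iodo-4-methylhept-3-en-1-yl]oxy}dimethylsilane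
Conditions: NaI (3 equiv), acetone, reflux
Reagents that add atoms: sodium iodide, [Na+].[I-]
Why: Finkelstein exchange, driven by precipitation of NaCl from acetone, turns the sluggish primary chloride into the iodide needed for a clean SN2 alkylation.

Step 4
Reactants: 8 isobutyronitrile; 7 tert-butyl{[(E)-7-iodo-4-methylhept-3-en-1-yl]oxy}dimethylsilane
Product: 10 (E)-9-[(tert-butyldimethylsilyl)oxy]-2,2,6-trimethylnon-6-enenitrile, via lithiated isobutyronitrile 9 (not isolated)
Conditions: LiN(i-Pr)2 (1.2 equiv), THF, −78 °C; then 7, −78 °C to rt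
Reagents that add atoms: none
Why: The tertiary nitrile-stabilised carbanion alkylates the unhindered primary iodide by SN2 (nitrile anion alkylation), which creates the quaternary C4 with its two methyl groups and brings in the carbon that becomes C5.

Step 5
Reactants: 10 (E)-9-[(tert-butyldimethylsilyl)oxy]-2,2,6-trimethylnon-6-enenitrile
Product: 12 (E)-9-[(tert-butyldimethylsilyl)oxy]-2,2,6-trimethylnon-6-enal, via N-aluminated aldimine 11 (not isolated)
Conditions: i-Bu2AlH (1.3 equiv), toluene, −78 to −40 °C; aq. KNaC4H4O6 (potassium sodium tartrate), then 10% aq. citric acid, 0 °C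
Reagents that add atoms: water, O
Why: i-Bu2AlH delivers a single hydride because the N-aluminated aldimine resists further reduction (partial reduction of a nitrile), and cold weak aqueous acid then hydrolyses it to the non-enolizable aldehyde without touching the silyl ether.

Step 6
Reactants: 13 triethyl 4-phosphonocrotonate
Product: 14 (E)-4-(diethoxyphosphoryl)but-2-enoic acid
Conditions: LiOH·H2O (1.05 equiv), THF/H2O, 0 °C to rt; 1 M HCl to pH 2
Reagents that add atoms: lithium hydroxide, [Li+].[OH-]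
Why: Saponification is selective because hydroxide attacks the carboxylic ethyl ester much faster than the phosphonate diethyl esters.

Step 7
Reactants: 14 (E)-4-(diethoxyphosphoryl)but-2-enoic acid; 15 (S)-1-(4-methoxyphenyl)ethanol
Product: 16 (S)-1-(4-methoxyphenyl)ethyl (E)-4-(diethoxyphosphoryl)but-2-enoate
Conditions: EDC·HCl (1.3 equiv), DMAP (0.1 equiv), CH2Cl2, 0 °C to rt
Reagents that add atoms: none
Why: Carbodiimide esterification with DMAP (Steglich esterification) acylates the alcohol oxygen without breaking the C–O bond of 15, so the (S) carbinol centre is carried over unchanged.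

Step 8
Reactants: 12 (E)-9-[(tert-butyldimethylsilyl)oxy]-2,2,6-trimethylnon-6-enal; 16 (S)-1-(4-methoxyphenyl)ethyl (E)-4-(diethoxyphosphoryl)but-2-enoate
Product: 18 (S)-1-(4-methoxyphenyl)ethyl (2E,4E,10E)-13-[(tert-butyldimethylsilyl)oxy]-6,6,10-trimethyltrideca-2,4,10-trienoate, via lithiated phosphonate 17 (not isolated)
Conditions: LiN(SiMe3)2 (1.05 equiv), 16 (1.1 equiv), THF, −78 °C; then 12, −78 °C to rt
Reagents that add atoms: none
Why: Horner–Wadsworth–Emmons olefination of the non-enolizable α-quaternary aldehyde with the stabilised phosphonocrotonate anion should form the C5=C6 bond with (E) geometry and leaves the (E) C7=C8 bond in place.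

Step 9
Reactants: 18 (S)-1-(4-methoxyphenyl)ethyl (2E,4E,10E)-13-[(tert-butyldimethylsilyl)oxy]-6,6,10-trimethyltrideca-2,4,10-trienoate
Product: 19 (S)-1-(4-methoxyphenyl)ethyl (1R,2R,4aR,8aS)-1-{2-[(tert-butyldimethylsilyl)oxy]ethyl}-5,5,8a-trimethyl-1,2,4a,5,6,7,8,8a-octahydronaphthalene-2-carboxylate
Conditions: toluene (0.01 M), BHT (cat.), 2,6-di-tert-butylpyridine (cat.), sealed tube, 190 °C; separation of the diastereomers on SiO2
Reagents that add atoms: none
Why: Heating folds the triene through a concerted, suprafacial [4+2] transition state in which the (2E,4E)-dienoate C8=C7–C6=C5 is the 4π partner and the trisubstituted C9=C10 alkene the 2π partner, forming C8–C9 and C5–C10; the closest known reaction type is the thermal type 1 intramolecular Diels–Alder reaction of 1,3,9-decatrienes bearing an ester on the diene terminus, which gives octalins. Ring B closes as the new six-membered cyclohexene that contains both new bonds and the C6=C7 alkene, and ring A closes in the fused mode as a six-membered carbocycle through the C5–C10 bond, with the tether C4–C3–C2–C1 folded as a chair. C9 and C10 are related by the (E)-alkene, which keeps C20 cis to C11; C8 follows from the (2E) geometry, which puts the ester cis to C4 and therefore axial and syn to C20 (labdane 8R, the epimer of the target at this carbon); C5 follows from the anti array, in which C1 points away from the diene and H5 ends trans to C20. The step needs anti over syn folding: in the anti chair C6 and C9 are both equatorial on the nascent ring A and only the C20 methyl is axial, whereas either syn array puts the diene arm C6 or the dienophile carbon C9 into an axial site, and the gem-dimethyl group at C4 favours the folded rotamer of the tether (Thorpe–Ingold effect). No facial bias is claimed for the remote carbinol centre of the ester, so the absolute sense is secured by separating the two trans-fused auxiliary diastereomers and keeping the (5R,8R,9R,10S) isomer. A Lewis acid is avoided because the tether forces the dienoate δ-carbon C5 onto the more substituted alkene carbon C10, against the polar preference, so acid activation would favour cationic side reactions of the alkene and loss of the acid-labile ester.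

Step 10
Reactants: 19 (S)-1-(4-methoxyphenyl)ethyl (1R,2R,4aR,8aS)-1-{2-[(tert-butyldimethylsilyl)oxy]ethyl}-5,5,8a-trimethyl-1,2,4a,5,6,7,8,8a-octahydronaphthalene-2-carboxylate
Product: 20 (S)-1-(4-methoxyphenyl)ethyl (1R,2S,4aR,8aS)-1-{2-[(tert-butyldimethylsilyl)oxy]ethyl}-5,5,8a-trimethyl-1,2,4a,5,6,7,8,8a-octahydronaphthalene-2-carboxylate
Conditions: KOt-Bu (0.3 equiv), t-BuOH/THF, 0 °C to rt, monitored; AcOH quench
Reagents that add atoms: none
Why: Reversible deprotonation of C8, which is α to the ester, and reprotonation at the same carbon (base-mediated epimerization of an ester α-stereocentre) moves the ester from the axial site syn to the C20 methyl to the equatorial site, the bulky alkoxide in its own alcohol does not transesterify the secondary benzylic ester, and the run is stopped before protonation at C6 can move the alkene into conjugation.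

Step 11
Reactants: 20 (S)-1-(4-methoxyphenyl)ethyl (1R,2S,4aR,8aS)-1-{2-[(tert-butyldimethylsilyl)oxy]ethyl}-5,5,8a-trimethyl-1,2,4a,5,6,7,8,8a-octahydronaphthalene-2-carboxylate
Product: 21 (S)-1-(4-methoxyphenyl)ethyl (1R,2S,4aR,8aS)-1-(2-hydroxyethyl)-5,5,8a-trimethyl-1,2,4a,5,6,7,8,8a-octahydronaphthalene-2-carboxylate
Conditions: Bu4NF (1.2 equiv), AcOH (1.2 equiv), THF, 0 °C to rt; crude product used at once
Reagents that add atoms: none
Why: Fluoride cleaves the Si–O bond (desilylation), and the acetic acid buffer keeps the liberated alkoxide from attacking the C17 ester (δ-lactone formation) or enolizing C8.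

Step 12
Reactants: 21 (S)-1-(4-methoxyphenyl)ethyl (1R,2S,4aR,8aS)-1-(2-hydroxyethyl)-5,5,8a-trimethyl-1,2,4a,5,6,7,8,8a-octahydronaphthalene-2-carboxylate
Product: 22 (S)-1-(4-methoxyphenyl)ethyl (1R,2S,4aR,8aS)-1-(2-iodoethyl)-5,5,8a-trimethyl-1,2,4a,5,6,7,8,8a-octahydronaphthalene-2-carboxylate
Conditions: I2 (1.3 equiv), PPh3 (1.3 equiv), imidazole (2 equiv), CH2Cl2, 0 °C
Reagents that add atoms: iodine, II
Why: Appel-type iodination converts the primary alcohol into the iodide by SN2 displacement of the oxyphosphonium group under imidazole-buffered conditions that spare the acid-labile ester.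

Step 13
Reactants: 23 propargyl alcohol
Product: 24 tert-butyl(diphenyl)(prop-2-yn-1-yloxy)silane
Conditions: TBDPSCl, imidazole, CH2Cl2, rt
Reagents that add atoms: tert-butyldiphenylsilyl chloride, CC(C)(C)[Si](Cl)(c1ccccc1)c1ccccc1
Why: Silylation (silyl ether protection) with the acid-stable TBDPS group masks the alcohol for the acetylide and hydroiodination steps.

Step 14
Reactants: 24 tert-butyl(diphenyl)(prop-2-yn-1-yloxy)silane
Product: 26 tert-butyl 4-[(tert-butyldiphenylsilyl)oxy]but-2-ynoate, via lithium acetylide 25 (not isolated)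
Conditions: n-BuLi (1.05 equiv), THF, −78 °C; Boc2O (1.1 equiv), −78 to 0 °C; H2O
Reagents that add atoms: di-tert-butyl dicarbonate, CC(C)(C)OC(=O)OC(=O)OC(C)(C)C
Why: The lithium acetylide is acylated by Boc2O (alkoxycarbonylation of an acetylide), which gives the tert-butyl ynoate that carries C13 to C16 of the side chain.

Step 15
Reactants: 26 tert-butyl 4-[(tert-butyldiphenylsilyl)oxy]but-2-ynoate
Product: 27 tert-butyl (Z)-4-[(tert-butyldiphenylsilyl)oxy]-3-iodobut-2-enoate
Conditions: NaI (1.5 equiv), AcOH (3 equiv), MeCN, 80 °C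
Reagents that add atoms: sodium iodide, [Na+].[I-]
Why: Conjugate hydroiodination of the ynoate (iodide adds to C13, then protonation of the allenolate anti to iodine) should give the (Z)-β-iodoenoate with iodine cis to the ester, the geometry that places C12 cis to C15 after coupling.

Step 16
Reactants: 22 (S)-1-(4-methoxyphenyl)ethyl (1R,2S,4aR,8aS)-1-(2-iodoethyl)-5,5,8a-trimethyl-1,2,4a,5,6,7,8,8a-octahydronaphthalene-2-carboxylate; 27 tert-butyl (Z)-4-[(tert-butyldiphenylsilyl)oxy]-3-iodobut-2-enoate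
Product: 29 tert-butyl (E)-4-[(tert-butyldiphenylsilyl)oxy]-3-{2-[(1R,2S,4aR,8aS)-2-{[(S)-1-(4-methoxyphenyl)ethoxy]carbonyl}-5,5,8a-trimethyl-1,2,4a,5,6,7,8,8a-octahydronaphthalen-1-yl]ethyl}but-2-enoate, via alkylzinc iodide 28 (not isolated)
Conditions: Zn dust (activated by BrCH2CH2Br and Me3SiCl), LiCl, THF, 35 °C; then 27 (1.2 equiv), PdCl2(dppf) (5 mol %), THF, rt
Reagents that add atoms: none
Why: Zinc inserts into the primary C–I bond in the presence of LiCl, and palladium-catalysed Negishi coupling of the alkylzinc with the vinyl iodide forms C12–C13 with retention of alkene geometry; C16 carries a silyl ether and not the acetate so that no allylic ester meets the palladium catalyst.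

Step 17
Reactants: 29 tert-butyl (E)-4-[(tert-butyldiphenylsilyl)oxy]-3-{2-[(1R,2S,4aR,8aS)-2-{[(S)-1-(4-methoxyphenyl)ethoxy]carbonyl}-5,5,8a-trimethyl-1,2,4a,5,6,7,8,8a-octahydronaphthalen-1-yl]ethyl}but-2-enoate
Product: 30 tert-butyl (E)-4-hydroxy-3-{2-[(1R,2S,4aR,8aS)-2-{[(S)-1-(4-methoxyphenyl)ethoxy]carbonyl}-5,5,8a-trimethyl-1,2,4a,5,6,7,8,8a-octahydronaphthalen-1-yl]ethyl}but-2-enoate
Conditions: Bu4NF (1.5 equiv), AcOH (1.5 equiv), THF, rt
Reagents that add atoms: none
Why: Buffered fluoride removes the TBDPS group (desilylation), and the freed hydroxymethyl group, being trans to the ester across C13=C14, cannot lactonize.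

Step 18
Reactants: 30 tert-butyl (E)-4-hydroxy-3-{2-[(1R,2S,4aR,8aS)-2-{[(S)-1-(4-methoxyphenyl)ethoxy]carbonyl}-5,5,8a-trimethyl-1,2,4a,5,6,7,8,8a-octahydronaphthalen-1-yl]ethyl}but-2-enoate
Product: 31 tert-butyl (E)-4-acetoxy-3-{2-[(1R,2S,4aR,8aS)-2-{[(S)-1-(4-methoxyphenyl)ethoxy]carbonyl}-5,5,8a-trimethyl-1,2,4a,5,6,7,8,8a-octahydronaphthalen-1-yl]ethyl}but-2-enoate
Conditions: Ac2O (2 equiv), pyridine, DMAP (cat.), CH2Cl2, 0 °C
Reagents that add atoms: acetic anhydride, CC(=O)OC(C)=O
Why: DMAP-catalysed acyl transfer from Ac2O (acetylation) converts the primary allylic alcohol into the C16 acetate.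

Step 19
Reactants: 31 tert-butyl (E)-4-acetoxy-3-{2-[(1R,2S,4aR,8aS)-2-{[(S)-1-(4-methoxyphenyl)ethoxy]carbonyl}-5,5,8a-trimethyl-1,2,4a,5,6,7,8,8a-octahydronaphthalen-1-yl]ethyl}but-2-enoate
Product: 32 (1R,2S,4aR,8aS)-1-[(3E)-3-(acetoxymethyl)-4-carboxybut-3-en-1-yl]-5,5,8a-trimethyl-1,2,4a,5,6,7,8,8a-octahydronaphthalene-2-carboxylic acid
Conditions: CF3CO2H/CH2Cl2 (1:4), Et3SiH (3 equiv), 0 °C to rt
Reagents that add atoms: none
Why: Acidolysis cleaves both esters by alkyl–oxygen fission through stabilised cations (tert-butyl, and 4-methoxy-α-methylbenzyl trapped by Et3SiH), which frees both acids without hydroxide and so should leave the acetate, the C8 stereocentre and both alkenes untouched.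

Compound list
1 | 5-chloropent-1-yne | C#CCCCCl | starting material
2 | ethylene oxide (oxirane) | C1CO1 | starting material
3 | [(E)-5-chloro-2-methylpent-1-en-1-yl]dimethylaluminium | C[Al](C)/C=C(\C)CCCCl | intermediate
4 | lithium butyl[(E)-5-chloro-2-methylpent-1-en-1-yl]dimethylaluminate | [Li+].CCCC[Al-](C)(C)/C=C(\C)CCCCl | intermediate
5 | (E)-7-chloro-4-methylhept-3-en-1-ol | OCC/C=C(\C)CCCCl | intermediate
6 | tert-butyl{[(E)-7-chloro-4-methylhept-3-en-1-yl]oxy}dimethylsilane | CC(C)(C)[Si](C)(C)OCC/C=C(\C)CCCCl | intermediate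
7 | tert-butyl{[(E)-7-iodo-4-methylhept-3-en-1-yl]oxy}dimethylsilane | CC(C)(C)[Si](C)(C)OCC/C=C(\C)CCCI | intermediate
8 | isobutyronitrile (2-methylpropanenitrile) | CC(C)C#N | starting material
9 | lithium 2-cyanopropan-2-ide | [Li+].C[C-](C)C#N | intermediate
10 | (E)-9-[(tert-butyldimethylsilyl)oxy]-2,2,6-trimethylnon-6-enenitrile | CC(C)(C)[Si](C)(C)OCC/C=C(\C)CCCC(C)(C)C#N | intermediate
11 | N-(diisobutylalumanyl) aldimine of aldehyde 12 | CC(C)(C)[Si](C)(C)OCC/C=C(\C)CCCC(C)(C)C=N[Al](CC(C)C)CC(C)C | intermediate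
12 | (E)-9-[(tert-butyldimethylsilyl)oxy]-2,2,6-trimethylnon-6-enal | CC(C)(C)[Si](C)(C)OCC/C=C(\C)CCCC(C)(C)C=O | intermediate
13 | triethyl 4-phosphonocrotonate | CCOC(=O)/C=C/CP(=O)(OCC)OCC | starting material
14 | (E)-4-(diethoxyphosphoryl)but-2-enoic acid | OC(=O)/C=C/CP(=O)(OCC)OCC | intermediate
15 | (S)-1-(4-methoxyphenyl)ethanol | C[C@H](O)c1ccc(OC)cc1 | starting material
16 | (S)-1-(4-methoxyphenyl)ethyl (E)-4-(diethoxyphosphoryl)but-2-enoate | CCOP(=O)(OCC)C/C=C/C(=O)O[C@@H](C)c1ccc(OC)cc1 | intermediate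
17 | lithium salt of the phosphorus-stabilised carbanion of 16 | [Li+].CCOP(=O)(OCC)[CH-]/C=C/C(=O)O[C@@H](C)c1ccc(OC)cc1 | intermediate
18 | (S)-1-(4-methoxyphenyl)ethyl (2E,4E,10E)-13-[(tert-butyldimethylsilyl)oxy]-6,6,10-trimethyltrideca-2,4,10-trienoate | CC(C)(C)[Si](C)(C)OCC/C=C(\C)CCCC(C)(C)/C=C/C=C/C(=O)O[C@@H](C)c1ccc(OC)cc1 | intermediate
19 | (S)-1-(4-methoxyphenyl)ethyl (1R,2R,4aR,8aS)-1-{2-[(tert-butyldimethylsilyl)oxy]ethyl}-5,5,8a-trimethyl-1,2,4a,5,6,7,8,8a-octahydronaphthalene-2-carboxylate (trans-fused, ester axial; labdane 5R,8R,9R,10S) | CC(C)(C)[Si](C)(C)OCC[C@@H]1[C@H](C(=O)O[C@@H](C)c3ccc(OC)cc3)C=C[C@@H]2C(C)(C)CCC[C@@]12C | intermediate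
20 | (S)-1-(4-methoxyphenyl)ethyl (1R,2S,4aR,8aS)-1-{2-[(tert-butyldimethylsilyl)oxy]ethyl}-5,5,8a-trimethyl-1,2,4a,5,6,7,8,8a-octahydronaphthalene-2-carboxylate (ester equatorial; labdane 5R,8S,9R,10S) | CC(C)(C)[Si](C)(C)OCC[C@@H]1[C@@H](C(=O)O[C@@H](C)c3ccc(OC)cc3)C=C[C@@H]2C(C)(C)CCC[C@@]12C | intermediate
21 | (S)-1-(4-methoxyphenyl)ethyl (1R,2S,4aR,8aS)-1-(2-hydroxyethyl)-5,5,8a-trimethyl-1,2,4a,5,6,7,8,8a-octahydronaphthalene-2-carboxylate | OCC[C@@H]1[C@@H](C(=O)O[C@@H](C)c3ccc(OC)cc3)C=C[C@@H]2C(C)(C)CCC[C@@]12C | intermediate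
22 | (S)-1-(4-methoxyphenyl)ethyl (1R,2S,4aR,8aS)-1-(2-iodoethyl)-5,5,8a-trimethyl-1,2,4a,5,6,7,8,8a-octahydronaphthalene-2-carboxylate | ICC[C@@H]1[C@@H](C(=O)O[C@@H](C)c3ccc(OC)cc3)C=C[C@@H]2C(C)(C)CCC[C@@]12C | intermediate
23 | propargyl alcohol (prop-2-yn-1-ol) | C#CCO | starting material
24 | tert-butyl(diphenyl)(prop-2-yn-1-yloxy)silane | C#CCO[Si](c1ccccc1)(c1ccccc1)C(C)(C)C | intermediate
25 | lithium acetylide of 24 | [Li]C#CCO[Si](c1ccccc1)(c1ccccc1)C(C)(C)C | intermediate
26 | tert-butyl 4-[(tert-butyldiphenylsilyl)oxy]but-2-ynoate | CC(C)(C)OC(=O)C#CCO[Si](c1ccccc1)(c1ccccc1)C(C)(C)C | intermediate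
27 | tert-butyl (Z)-4-[(tert-butyldiphenylsilyl)oxy]-3-iodobut-2-enoate | CC(C)(C)OC(=O)/C=C(\I)CO[Si](c1ccccc1)(c1ccccc1)C(C)(C)C | intermediate
28 | {2-[(1R,2S,4aR,8aS)-2-{[(S)-1-(4-methoxyphenyl)ethoxy]carbonyl}-5,5,8a-trimethyl-1,2,4a,5,6,7,8,8a-octahydronaphthalen-1-yl]ethyl}zinc iodide | I[Zn]CC[C@@H]1[C@@H](C(=O)O[C@@H](C)c3ccc(OC)cc3)C=C[C@@H]2C(C)(C)CCC[C@@]12C | intermediate
29 | tert-butyl (E)-4-[(tert-butyldiphenylsilyl)oxy]-3-{2-[(1R,2S,4aR,8aS)-2-{[(S)-1-(4-methoxyphenyl)ethoxy]carbonyl}-5,5,8a-trimethyl-1,2,4a,5,6,7,8,8a-octahydronaphthalen-1-yl]ethyl}but-2-enoate | CC(C)(C)OC(=O)/C=C(/CO[Si](c4ccccc4)(c5ccccc5)C(C)(C)C)CC[C@@H]1[C@@H](C(=O)O[C@@H](C)c3ccc(OC)cc3)C=C[C@@H]2C(C)(C)CCC[C@@]12C | intermediate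
30 | tert-butyl (E)-4-hydroxy-3-{2-[(1R,2S,4aR,8aS)-2-{[(S)-1-(4-methoxyphenyl)ethoxy]carbonyl}-5,5,8a-trimethyl-1,2,4a,5,6,7,8,8a-octahydronaphthalen-1-yl]ethyl}but-2-enoate | CC(C)(C)OC(=O)/C=C(/CO)CC[C@@H]1[C@@H](C(=O)O[C@@H](C)c3ccc(OC)cc3)C=C[C@@H]2C(C)(C)CCC[C@@]12C | intermediate
31 | tert-butyl (E)-4-acetoxy-3-{2-[(1R,2S,4aR,8aS)-2-{[(S)-1-(4-methoxyphenyl)ethoxy]carbonyl}-5,5,8a-trimethyl-1,2,4a,5,6,7,8,8a-octahydronaphthalen-1-yl]ethyl}but-2-enoate | CC(C)(C)OC(=O)/C=C(/COC(C)=O)CC[C@@H]1[C@@H](C(=O)O[C@@H](C)c3ccc(OC)cc3)C=C[C@@H]2C(C)(C)CCC[C@@]12C | intermediate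
32 | (1R,2S,4aR,8aS)-1-[(3E)-3-(acetoxymethyl)-4-carboxybut-3-en-1-yl]-5,5,8a-trimethyl-1,2,4a,5,6,7,8,8a-octahydronaphthalene-2-carboxylic acid (labdane 5R,8S,9R,10S,13E) | CC(=O)OC/C(=C/C(=O)O)CC[C@@H]1[C@@H](C(=O)O)C=C[C@@H]2C(C)(C)CCC[C@@]12C | target

Total step count: 19 (14 in the main line, 2 for phosphonate 16, 3 for vinyl iodide 27).
Longest linear sequence: 14 steps (steps 1–5, 8–12 and 16–19).

Steps most likely to fail

Step 9. The tether may fold partly through the syn array, and the ester auxiliary may exert no facial preference, so that the wanted adduct forms as the minor part of a mixture of diastereomers that resists separation. The fallback replaces separation of covalent diastereomers by a classical salt resolution; it sets out from 12 and comes back at 20. Aldehyde 12 is olefinated with commercial phosphonate 13 (LiN(SiMe3)2, THF) to ethyl (2E,4E,10E)-13-[(tert-butyldimethylsilyl)oxy]-6,6,10-trimethyltrideca-2,4,10-trienoate F1, which is cyclized thermally as in step 9 to the racemic trans-fused axial ethyl ester F2. NaOEt in EtOH equilibrates C8 to the racemic equatorial ethyl ester F3, and KOH in aqueous EtOH gives the racemic equatorial acid F4. The acid is resolved by crystallization with 1-phenylethylamine (whichever enantiomer gives the less soluble salt of the wanted acid) as the 1-phenylethylammonium (1R,2S,4aR,8aS)-carboxylate F5. Aqueous KHSO4 frees the (1R,2S,4aR,8aS)-acid F6, which is esterified with 15 (EDC·HCl, DMAP, CH2Cl2) to give 20.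

Step 10. Reprotonation of the dienolate at C6 in place of C8 would move the alkene into conjugation with the ester and erase the C8 stereocentre, and reprotonation from the face away from the C20 methyl would return the axial ester, so equilibration may stall or overshoot. The fallback sets C8 by diene geometry in place of equilibration; it sets out from 12 and comes back at 20. Aldehyde 12 is homologated with Ph3P=CHCHO (toluene, 90 °C) to (2E,8E)-11-[(tert-butyldimethylsilyl)oxy]-4,4,8-trimethylundeca-2,8-dienal F7. Alcohol 15 is acylated with bromoacetyl bromide (pyridine, CH2Cl2) to (S)-1-(4-methoxyphenyl)ethyl bromoacetate F8, which with diphenyl phosphite and Et3N gives (S)-1-(4-methoxyphenyl)ethyl (diphenoxyphosphoryl)acetate F9. Ando olefination of F7 with F9 (NaH, THF, −78 °C) gives (S)-1-(4-methoxyphenyl)ethyl (2Z,4E,10E)-13-[(tert-butyldimethylsilyl)oxy]-6,6,10-trimethyltrideca-2,4,10-trienoate F10. Its thermal cycloaddition through the same anti array places the ester trans to C4, that is equatorial, and so should deliver 20 directly after separation of the auxiliary diastereomers.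

Step 16. Zinc insertion into the iodide may stay incomplete, or the alkylzinc may be protonated or lose a β-hydrogen on palladium, so that the side chain is reduced or eliminated in place of being coupled. The fallback sets out from 22 and 27 and comes back at 29: a nickel-catalysed reductive cross-electrophile coupling of the two iodides without a preformed organometal (NiBr2(dme), 4,4'-di-tert-butyl-2,2'-bipyridine, Mn powder, DMA, rt) joins C12 to C13 directly. This fallback makes no further compound (F0).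

Further compounds
F1 | step 9 | ethyl (2E,4E,10E)-13-[(tert-butyldimethylsilyl)oxy]-6,6,10-trimethyltrideca-2,4,10-trienoate | CCOC(=O)/C=C/C=C/C(C)(C)CCC/C(C)=C/CCO[Si](C)(C)C(C)(C)C
F2 | step 9 | ethyl (1R*,2R*,4aR*,8aS*)-1-{2-[(tert-butyldimethylsilyl)oxy]ethyl}-5,5,8a-trimethyl-1,2,4a,5,6,7,8,8a-octahydronaphthalene-2-carboxylate (racemate, one enantiomer drawn) | CC(C)(C)[Si](C)(C)OCC[C@@H]1[C@H](C(=O)OCC)C=C[C@@H]2C(C)(C)CCC[C@@]12C
F3 | step 9 | ethyl (1R*,2S*,4aR*,8aS*)-1-{2-[(tert-butyldimethylsilyl)oxy]ethyl}-5,5,8a-trimethyl-1,2,4a,5,6,7,8,8a-octahydronaphthalene-2-carboxylate (racemate, one enantiomer drawn) | CC(C)(C)[Si](C)(C)OCC[C@@H]1[C@@H](C(=O)OCC)C=C[C@@H]2C(C)(C)CCC[C@@]12C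
F4 | step 9 | (1R*,2S*,4aR*,8aS*)-1-{2-[(tert-butyldimethylsilyl)oxy]ethyl}-5,5,8a-trimethyl-1,2,4a,5,6,7,8,8a-octahydronaphthalene-2-carboxylic acid (racemate, one enantiomer drawn) | CC(C)(C)[Si](C)(C)OCC[C@@H]1[C@@H](C(=O)O)C=C[C@@H]2C(C)(C)CCC[C@@]12C
F5 | step 9 | 1-phenylethylammonium (1R,2S,4aR,8aS)-1-{2-[(tert-butyldimethylsilyl)oxy]ethyl}-5,5,8a-trimethyl-1,2,4a,5,6,7,8,8a-octahydronaphthalene-2-carboxylate (single enantiomer of the amine, drawn without its configuration) | CC(C)(C)[Si](C)(C)OCC[C@@H]1[C@@H](C(=O)[O-])C=C[C@@H]2C(C)(C)CCC[C@@]12C.CC([NH3+])c3ccccc3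
F6 | step 9 | (1R,2S,4aR,8aS)-1-{2-[(tert-butyldimethylsilyl)oxy]ethyl}-5,5,8a-trimethyl-1,2,4a,5,6,7,8,8a-octahydronaphthalene-2-carboxylic acid (single enantiomer) | CC(C)(C)[Si](C)(C)OCC[C@@H]1[C@@H](C(=O)O)C=C[C@@H]2C(C)(C)CCC[C@@]12C
F7 | step 10 | (2E,8E)-11-[(tert-butyldimethylsilyl)oxy]-4,4,8-trimethylundeca-2,8-dienal | CC(C)(C)[Si](C)(C)OCC/C=C(\C)CCCC(C)(C)/C=C/C=O
F8 | step 10 | (S)-1-(4-methoxyphenyl)ethyl bromoacetate | BrCC(=O)O[C@@H](C)c1ccc(OC)cc1
F9 | step 10 | (S)-1-(4-methoxyphenyl)ethyl (diphenoxyphosphoryl)acetate | O=C(CP(=O)(Oc1ccccc1)Oc1ccccc1)O[C@@H](C)c1ccc(OC)cc1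
F10 | step 10 | (S)-1-(4-methoxyphenyl)ethyl (2Z,4E,10E)-13-[(tert-butyldimethylsilyl)oxy]-6,6,10-trimethyltrideca-2,4,10-trienoate | CC(C)(C)[Si](C)(C)OCC/C=C(\C)CCCC(C)(C)/C=C/C=C\C(=O)O[C@@H](C)c1ccc(OC)cc1
F0 | step 16 | none | none
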